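**Retrosynthetic overview**
1. The target is (−)-epiafzelechin-(4β→6)-(−)-epicatechin 3-O-gallate; the gallate goes on O3′ last, and one hydrogenolysis removes eleven benzyl ethers and a C8′ bromine.
2. Key disconnection: C4–C4a of the upper pyran (ring C). The feature used is that upper C4 is a diarylmethine carbon bonded to C6′ of ring D, whose O5′ and O7′ (ortho) and O1′ (para) stabilise a cation at C4, while ring A already sits on O1 at C2; ionising a C4 carbinol lets the ortho carbon of the 3,5-dibenzyloxyphenoxy ring close ring C.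
3. The C4 carbinol comes from a C6′ arylmagnesium of benzylated 8′-bromoepicatechin (iodine–magnesium exchange; bromine blocks C8′) and a three-carbon aldehyde carrying the C3 benzyloxy and C2 aryloxy groups.
4. The aldehyde comes from methyl 3,4-O-isopropylidene-L-threonate: C3 from the chiral pool, C2 by chelation-controlled ketone reduction then Mitsunobu inversion, the aldehyde carbon (C4) by glycol cleavage.
5. Ring order: rings D, F and E come intact from (−)-epicatechin, rings A and B are preformed arenes, and ring C is the only ring made, in the key step.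

Key step: step 12

Remark: the compounds marked as starting materials in the list are taken as purchasable; the carbinol made in step 11 is carried as both C4 epimers (C4 left undefined in its SMILES) because that centre is lost on ionisation.

Step 1
Reactants: 1 (−)-epicatechin
Product: 2 5,7,3′,4′-tetra-O-benzyl-(−)-epicatechin [(2R,3R)-5,7-bis(benzyloxy)-2-[3,4-bis(benzyloxy)phenyl]chroman-3-ol]
Conditions: BnBr (4.4 equiv), K2CO3, DMF, 0 °C → rt
Reagents that add atoms: benzyl bromide, BrCc1ccccc1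
Why: Williamson O-benzylation of the four phenols with K2CO3, a base too weak to deprotonate the secondary 3-OH, so the alcohol stays free and no stereocentre is touched.

Step 2
Reactants: 2 5,7,3′,4′-tetra-O-benzyl-(−)-epicatechin
Product: 3 8-bromo-5,7,3′,4′-tetra-O-benzyl-(−)-epicatechin
Conditions: NBS (1.0 equiv), CH2Cl2, −78 °C → rt
Reagents that add atoms: N-bromosuccinimide, O=C1CCC(=O)N1Br
Why: Electrophilic aromatic bromination should go to C8 of the trioxygenated ring, the less hindered of its two free positions (C6 lies between two benzyloxy groups), which installs the blocking group.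

Step 3
Reactants: 3 8-bromo-5,7,3′,4′-tetra-O-benzyl-(−)-epicatechin
Product: 4 8-bromo-6-iodo-5,7,3′,4′-tetra-O-benzyl-(−)-epicatechin
Conditions: NIS (1.1 equiv), CF3CO2H (cat.), CH2Cl2, 0 °C, dark
Reagents that add atoms: N-iodosuccinimide, O=C1CCC(=O)N1I
Why: Electrophilic aromatic iodination at C6, the only free position left on the most electron-rich ring, gives an iodide that can be metalated selectively beside the C8 bromide.

Step 4
Reactants: 5 methyl 3,4-O-isopropylidene-L-threonate [methyl (2R)-2-[(4S)-2,2-dimethyl-1,3-dioxolan-4-yl]-2-hydroxyacetate]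
Product: 6 methyl 2-O-benzyl-3,4-O-isopropylidene-L-threonate
Conditions: BnBr, Ag2O, CH2Cl2, rt, dark
Reagents that add atoms: benzyl bromide, BrCc1ccccc1
Why: Ag2O-promoted Williamson benzylation of the α-hydroxy ester runs without a strong base, so the α-centre (the future C3) is not epimerised.

Step 5
Reactants: 6 methyl 2-O-benzyl-3,4-O-isopropylidene-L-threonate
Product: 7 (2R)-2-(benzyloxy)-2-[(4S)-2,2-dimethyl-1,3-dioxolan-4-yl]-N-methoxy-N-methylacetamide
Conditions: MeNH(OMe)·HCl, i-PrMgCl, THF, −20 °C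
Reagents that add atoms: N,O-dimethylhydroxylamine hydrochloride, Cl.CNOC
Why: Aminolysis of the ester by the magnesium amide of N,O-dimethylhydroxylamine (Weinreb amide formation) is fast at low temperature and should leave the α-alkoxy centre intact.

Step 6
Reactants: 7 the Weinreb amide; 8 4-(benzyloxy)phenylmagnesium bromide (THF solution)
Product: 9 (2R)-2-(benzyloxy)-1-[4-(benzyloxy)phenyl]-2-[(4S)-2,2-dimethyl-1,3-dioxolan-4-yl]ethan-1-one
Conditions: THF, 0 °C; aq. NH4Cl
Reagents that add atoms: none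
Why: Weinreb ketone synthesis, in which the chelated tetrahedral intermediate stops at single addition and releases the aryl ketone on work-up.

Step 7
Reactants: 9 the aryl ketone
Product: 10 (1S,2S)-2-(benzyloxy)-1-[4-(benzyloxy)phenyl]-2-[(4S)-2,2-dimethyl-1,3-dioxolan-4-yl]ethan-1-ol (1,2-anti)
Conditions: Zn(BH4)2 (ethereal stock solution), Et2O, −30 → 0 °C; aq. NH4Cl
Reagents that add atoms: none
Why: Chelation-controlled hydride reduction: zinc bridges the carbonyl and α-benzyloxy oxygens in a five-membered chelate and hydride adds from the face of the α-hydrogen, setting the carbinol (future C2) anti to the C3 benzyloxy group.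

Step 8
Reactants: 10 the anti alcohol; 11 3,5-bis(benzyloxy)phenol
Product: 12 (4S)-4-[(1S,2R)-1-(benzyloxy)-2-[3,5-bis(benzyloxy)phenoxy]-2-[4-(benzyloxy)phenyl]ethyl]-2,2-dimethyl-1,3-dioxolane (ether oxygens syn)
Conditions: PPh3, DIAD, toluene, 0 °C → rt
Reagents that add atoms: none
Why: Mitsunobu etherification with the phenol displaces the oxyphosphonium group by SN2 with inversion at the benzylic carbon, turning the anti alcohol into the syn (threo) aryl ether that corresponds to a 2,3-cis flavan; toluene is chosen to disfavour ionisation.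

Step 9
Reactants: 12 the acetonide
Product: 13 (2S,3R,4R)-3-(benzyloxy)-4-[3,5-bis(benzyloxy)phenoxy]-4-[4-(benzyloxy)phenyl]butane-1,2-diol
Conditions: AcOH/H2O (4:1), 40 °C
Reagents that add atoms: none
Why: Mild acid-catalysed acetal hydrolysis should free the terminal diol, while the benzylic aryl ether, flanked by β-oxygens that disfavour ionisation, should survive.

Step 10
Reactants: 13 the diol
Product: 14 (2S,3R)-2-(benzyloxy)-3-[3,5-bis(benzyloxy)phenoxy]-3-[4-(benzyloxy)phenyl]propanal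
Conditions: NaIO4, THF/pH 7 buffer, 0 °C; used crude
Reagents that add atoms: none
Why: Periodate glycol cleavage removes the sacrificial CH2OH carbon under neutral conditions and unmasks the aldehyde (future C4) without epimerising the adjacent centre.

Step 11
Reactants: 4 8-bromo-6-iodo-5,7,3′,4′-tetra-O-benzyl-(−)-epicatechin; 14 the aldehyde
Product: 16 8-bromo-6-[(2R,3R)-2-(benzyloxy)-3-[3,5-bis(benzyloxy)phenoxy]-3-[4-(benzyloxy)phenyl]-1-hydroxypropyl]-5,7,3′,4′-tetra-O-benzyl-(−)-epicatechin (both epimers at the new carbinol carbon), via arylmagnesium chloride 15 (not isolated)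
Conditions: 4 (1.3 equiv), i-PrMgCl·LiCl (2.6 equiv), THF, −30 °C; then 14, −60 → −10 °C; pH 7 buffer
Reagents that add atoms: none
Why: The first equivalent of i-PrMgCl·LiCl deprotonates the 3-OH and the second performs iodine–magnesium exchange at the iodide, which is far faster than exchange at the electron-rich bromide; 1,2-addition of the aryl Grignard to the aldehyde then forms the C6′–C4 bond, and the new carbinol centre is left uncontrolled because it is lost in step 12.

Step 12
Reactants: 16 the C4 carbinol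
Product: 18 3,5,7,4′-tetra-O-benzyl-(−)-epiafzelechin-(4β→6)-8-bromo-5,7,3′,4′-tetra-O-benzyl-(−)-epicatechin, via C4 benzylic cation 17 (not isolated)
Conditions: BF3·OEt2 (2 equiv), CH2Cl2 (0.005 M), −78 → −40 °C; Et3N, then aq. NaHCO3
Reagents that add atoms: none
Why: BF3 coordinates the C4 hydroxyl of 16 and loss of water gives cation 17, a benzylic ion delocalised into ring D onto O5′ and O7′ (ortho) and O1′ (para), which the ortho carbon of the 3,5-dibenzyloxyphenoxy group on C2 (activated by O1 and two benzyloxy groups) attacks before rearomatising by proton loss. The closest known reaction type is the acid-mediated intramolecular Friedel–Crafts alkylation of aryl 3-aryl-3-hydroxypropyl ethers to 4-arylchromans. Ring C (O1, C2, C3, C4, C4a, C8a) closes as a six-membered ring by C4–C4a bond formation, with the C4a=C8a bond of the attacking arene inside the new ring. The new C4 stereocentre is controlled by C2 and C3: in the chair-like transition state the C2 aryl group is equatorial, the cis C3 benzyloxy group is axial, and ring D goes pseudoaxial on the face opposite O3, away from the peri C5 benzyloxy group, which should give the 3,4-trans (4β) isomer from either C4 epimer of 16. The step needs site selectivity for the phenoxy ortho carbon (the two are equivalent): the 4-benzyloxyphenyl ring could only close a five-membered ring through a carbon meta to its oxygen, the benzyl rings are unactivated, C8′ carries bromine, and the O3′ hydroxyl could only form a strained bridged ether reversibly. High dilution and low temperature are used to suppress intermolecular alkylation, loss of H3 from the cation and acid cleavage of the new bonds.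

Step 13
Reactants: 18 the benzylated 8′-bromo dimer; 19 3,4,5-tris(benzyloxy)benzoic acid
Product: 20 3,5,7,4′-tetra-O-benzyl-(−)-epiafzelechin-(4β→6)-8-bromo-5,7,3′,4′-tetra-O-benzyl-(−)-epicatechin 3-O-[3,4,5-tris(benzyloxy)benzoate]
Conditions: DCC, DMAP (cat.), CH2Cl2, rt
Reagents that add atoms: none
Why: Steglich esterification acylates the only free hydroxyl, the secondary O3′ of the lower unit, with retention at C3′.

Step 14
Reactants: 20 the fully protected gallate
Product: 21 (−)-epiafzelechin-(4β→6)-(−)-epicatechin 3-O-gallate (CNP0210310.1; upper unit 2R,3R,4S, lower unit 2R,3R)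
Conditions: H2 (1 atm), Pd(OH)2/C, Et3N (1.5 equiv), THF/MeOH, rt
Reagents that add atoms: none
Why: Catalytic hydrogenolysis cleaves all eleven benzyl ethers and, with Et3N taking up HBr, the aryl C–Br bond, while the ester, the pyran C2–O bonds and the C4–C6′ bond are not hydrogenolysed under these conditions. The C4 descriptor changes from R in 18 and 20 to S in 21 only through the priority rules.

**Compound list**
1 | (−)-epicatechin | O[C@@H]1Cc2c(O)cc(O)cc2O[C@@H]1c1ccc(O)c(O)c1 | starting material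
2 | 5,7,3′,4′-tetra-O-benzyl-(−)-epicatechin | O[C@@H]1Cc2c(OCc3ccccc3)cc(OCc3ccccc3)cc2O[C@@H]1c1ccc(OCc2ccccc2)c(OCc2ccccc2)c1 | intermediate
3 | 8-bromo-5,7,3′,4′-tetra-O-benzyl-(−)-epicatechin | O[C@@H]1Cc2c(OCc3ccccc3)cc(OCc3ccccc3)c(Br)c2O[C@@H]1c1ccc(OCc2ccccc2)c(OCc2ccccc2)c1 | intermediate
4 | 8-bromo-6-iodo-5,7,3′,4′-tetra-O-benzyl-(−)-epicatechin | O[C@@H]1Cc2c(OCc3ccccc3)c(I)c(OCc3ccccc3)c(Br)c2O[C@@H]1c1ccc(OCc2ccccc2)c(OCc2ccccc2)c1 | intermediate
5 | methyl 3,4-O-isopropylidene-L-threonate | COC(=O)[C@H](O)[C@@H]1COC(C)(C)O1 | starting material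
6 | methyl 2-O-benzyl-3,4-O-isopropylidene-L-threonate | COC(=O)[C@H](OCc1ccccc1)[C@@H]1COC(C)(C)O1 | intermediate
7 | (2R)-2-(benzyloxy)-2-[(4S)-2,2-dimethyl-1,3-dioxolan-4-yl]-N-methoxy-N-methylacetamide | CON(C)C(=O)[C@H](OCc1ccccc1)[C@@H]1COC(C)(C)O1 | intermediate
8 | 4-(benzyloxy)phenylmagnesium bromide | Br[Mg]c1ccc(OCc2ccccc2)cc1 | starting material
9 | (2R)-2-(benzyloxy)-1-[4-(benzyloxy)phenyl]-2-[(4S)-2,2-dimethyl-1,3-dioxolan-4-yl]ethan-1-one | O=C(c1ccc(OCc2ccccc2)cc1)[C@H](OCc1ccccc1)[C@@H]1COC(C)(C)O1 | intermediate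
10 | (1S,2S)-2-(benzyloxy)-1-[4-(benzyloxy)phenyl]-2-[(4S)-2,2-dimethyl-1,3-dioxolan-4-yl]ethan-1-ol | O[C@@H](c1ccc(OCc2ccccc2)cc1)[C@H](OCc1ccccc1)[C@@H]1COC(C)(C)O1 | intermediate
11 | 3,5-bis(benzyloxy)phenol | Oc1cc(OCc2ccccc2)cc(OCc2ccccc2)c1 | starting material
12 | (4S)-4-[(1S,2R)-1-(benzyloxy)-2-[3,5-bis(benzyloxy)phenoxy]-2-[4-(benzyloxy)phenyl]ethyl]-2,2-dimethyl-1,3-dioxolane | c1c(OCc2ccccc2)cc(OCc2ccccc2)cc1O[C@H](c1ccc(OCc2ccccc2)cc1)[C@H](OCc1ccccc1)[C@@H]1COC(C)(C)O1 | intermediate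
13 | (2S,3R,4R)-3-(benzyloxy)-4-[3,5-bis(benzyloxy)phenoxy]-4-[4-(benzyloxy)phenyl]butane-1,2-diol | OC[C@H](O)[C@@H](OCc1ccccc1)[C@H](Oc1cc(OCc2ccccc2)cc(OCc2ccccc2)c1)c1ccc(OCc2ccccc2)cc1 | intermediate
14 | (2S,3R)-2-(benzyloxy)-3-[3,5-bis(benzyloxy)phenoxy]-3-[4-(benzyloxy)phenyl]propanal | O=C[C@@H](OCc1ccccc1)[C@H](Oc1cc(OCc2ccccc2)cc(OCc2ccccc2)c1)c1ccc(OCc2ccccc2)cc1 | intermediate
15 | C6 arylmagnesium chloride of 4 with the 3-hydroxyl as its chloromagnesium alkoxide | Cl[Mg]O[C@@H]1Cc2c(OCc3ccccc3)c([Mg]Cl)c(OCc3ccccc3)c(Br)c2O[C@@H]1c1ccc(OCc2ccccc2)c(OCc2ccccc2)c1 | intermediate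
16 | 8-bromo-6-[(2R,3R)-2-(benzyloxy)-3-[3,5-bis(benzyloxy)phenoxy]-3-[4-(benzyloxy)phenyl]-1-hydroxypropyl]-5,7,3′,4′-tetra-O-benzyl-(−)-epicatechin (both carbinol epimers) | O[C@@H]1Cc2c(OCc3ccccc3)c(C(O)[C@@H](OCc3ccccc3)[C@H](Oc3cc(OCc4ccccc4)cc(OCc4ccccc4)c3)c3ccc(OCc4ccccc4)cc3)c(OCc3ccccc3)c(Br)c2O[C@@H]1c1ccc(OCc2ccccc2)c(OCc2ccccc2)c1 | intermediate
17 | C4 benzylic cation derived from 16 | O[C@@H]1Cc2c(OCc3ccccc3)c([CH+][C@@H](OCc3ccccc3)[C@H](Oc3cc(OCc4ccccc4)cc(OCc4ccccc4)c3)c3ccc(OCc4ccccc4)cc3)c(OCc3ccccc3)c(Br)c2O[C@@H]1c1ccc(OCc2ccccc2)c(OCc2ccccc2)c1 | intermediate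
18 | 3,5,7,4′-tetra-O-benzyl-(−)-epiafzelechin-(4β→6)-8-bromo-5,7,3′,4′-tetra-O-benzyl-(−)-epicatechin (upper unit 2R,3R,4R; 2,3-cis-3,4-trans) | O[C@@H]1Cc2c(OCc3ccccc3)c([C@H]3c4c(OCc5ccccc5)cc(OCc5ccccc5)cc4O[C@H](c4ccc(OCc5ccccc5)cc4)[C@@H]3OCc3ccccc3)c(OCc3ccccc3)c(Br)c2O[C@@H]1c1ccc(OCc2ccccc2)c(OCc2ccccc2)c1 | intermediate
19 | 3,4,5-tris(benzyloxy)benzoic acid | OC(=O)c1cc(OCc2ccccc2)c(OCc2ccccc2)c(OCc2ccccc2)c1 | starting material
20 | 3-O-[3,4,5-tris(benzyloxy)benzoate] of 18 (ester on O3 of the lower unit) | O=C(O[C@@H]1Cc2c(OCc3ccccc3)c([C@H]3c4c(OCc5ccccc5)cc(OCc5ccccc5)cc4O[C@H](c4ccc(OCc5ccccc5)cc4)[C@@H]3OCc3ccccc3)c(OCc3ccccc3)c(Br)c2O[C@@H]1c1ccc(OCc2ccccc2)c(OCc2ccccc2)c1)c1cc(OCc2ccccc2)c(OCc2ccccc2)c(OCc2ccccc2)c1 | intermediate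
21 | (−)-epiafzelechin-(4β→6)-(−)-epicatechin 3-O-gallate (CNP0210310.1) | O=C(O[C@@H]1Cc2c(cc(O)c([C@H]3c4c(O)cc(O)cc4O[C@H](c4ccc(O)cc4)[C@@H]3O)c2O)O[C@@H]1c1ccc(O)c(O)c1)c1cc(O)c(O)c(O)c1 | target

**Count and risks**
Total: 14 steps. Longest linear sequence: 11 steps (5 → 21, steps 4–14); the epicatechin branch contributes 3 steps before the union in step 11.

Steps most likely to fail:

Step 12 (key step). The cation may lose H3 to give an enol ether, the facial selectivity of ring closure may be poor, or the acid may reopen the new C4–aryl bonds. Fallback: close ring C first and make the interflavan bond second. Aldehyde 14 is treated with a mild Lewis acid (MgBr2·OEt2, CH2Cl2, −78 °C) so that the phenoxy ortho carbon adds to the aldehyde, giving the flavan-4-ol (2R,3R)-3,5,7-tris(benzyloxy)-2-[4-(benzyloxy)phenyl]chroman-4-ol F1. F1 is then ionised with catalytic TMSOTf at −78 °C in the presence of excess bromide 3; because C8 of 3 is blocked, its C6 should attack the cyclic C4 cation anti to the axial 3-benzyloxy group. This known flavan-4-ol/flavan condensation sets out from 14 and 3 and returns to the route at 18.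

Step 8. The oxyphosphonium ion of 10 may ionise, because the 4-benzyloxyphenyl group stabilises a benzylic cation, giving ether with partial retention, or it may undergo E2 loss to an enol ether. Fallback: make the C2–O1 bond at the aryl carbon, with retention at C2. Amide 7 is reduced with i-Bu2AlH to the aldehyde (2R)-2-(benzyloxy)-2-[(4S)-2,2-dimethyl-1,3-dioxolan-4-yl]acetaldehyde F2. Grignard reagent 8 is added under chelation control (MgBr2·OEt2, CH2Cl2, −78 °C) to give the syn alcohol (1R,2S)-2-(benzyloxy)-1-[4-(benzyloxy)phenyl]-2-[(4S)-2,2-dimethyl-1,3-dioxolan-4-yl]ethan-1-ol F3, the carbinol epimer of 10. F3 is O-arylated with 1-bromo-3,5-bis(benzyloxy)benzene by palladium-catalysed C–O coupling ([(allyl)PdCl]2, RockPhos, Cs2CO3, toluene, 90 °C), which does not touch the carbinol carbon. The fallback sets out from 7 and returns at 12.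

Step 11. The hindered arylmagnesium 15 may deprotonate the α-carbon of aldehyde 14, followed by β-loss of the aryloxide, or the exchange may be incomplete. Fallback: form the C6′–C4 bond by acylation and the carbinol by reduction. Aldehyde 14 is oxidised (Pinnick: NaClO2, NaH2PO4, 2-methyl-2-butene) to (2S,3R)-2-(benzyloxy)-3-[3,5-bis(benzyloxy)phenoxy]-3-[4-(benzyloxy)phenyl]propanoic acid F4. F4 is coupled with N,O-dimethylhydroxylamine (EDC, HOBt) to the Weinreb amide (2S,3R)-2-(benzyloxy)-3-[3,5-bis(benzyloxy)phenoxy]-3-[4-(benzyloxy)phenyl]-N-methoxy-N-methylpropanamide F5, whose α-proton is much less acidic. Arylmagnesium 15 adds to F5 to give the C4 ketone 8-bromo-6-[(2S,3R)-2-(benzyloxy)-3-[3,5-bis(benzyloxy)phenoxy]-3-[4-(benzyloxy)phenyl]propanoyl]-5,7,3′,4′-tetra-O-benzyl-(−)-epicatechin F6, and Luche reduction (NaBH4, CeCl3·7H2O, THF/MeOH, −20 °C) gives the carbinol. The fallback sets out from 14 and returns at 16.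

**Further compounds**
F1 | step 12 | (2R,3R)-3,5,7-tris(benzyloxy)-2-[4-(benzyloxy)phenyl]chroman-4-ol (both C4 epimers) | OC1c2c(OCc3ccccc3)cc(OCc3ccccc3)cc2O[C@H](c2ccc(OCc3ccccc3)cc2)[C@@H]1OCc1ccccc1
F2 | step 8 | (2R)-2-(benzyloxy)-2-[(4S)-2,2-dimethyl-1,3-dioxolan-4-yl]acetaldehyde | O=C[C@H](OCc1ccccc1)[C@@H]1COC(C)(C)O1
F3 | step 8 | (1R,2S)-2-(benzyloxy)-1-[4-(benzyloxy)phenyl]-2-[(4S)-2,2-dimethyl-1,3-dioxolan-4-yl]ethan-1-ol | O[C@H](c1ccc(OCc2ccccc2)cc1)[C@H](OCc1ccccc1)[C@@H]1COC(C)(C)O1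
F4 | step 11 | (2S,3R)-2-(benzyloxy)-3-[3,5-bis(benzyloxy)phenoxy]-3-[4-(benzyloxy)phenyl]propanoic acid | OC(=O)[C@@H](OCc1ccccc1)[C@H](Oc1cc(OCc2ccccc2)cc(OCc2ccccc2)c1)c1ccc(OCc2ccccc2)cc1
F5 | step 11 | (2S,3R)-2-(benzyloxy)-3-[3,5-bis(benzyloxy)phenoxy]-3-[4-(benzyloxy)phenyl]-N-methoxy-N-methylpropanamide | CON(C)C(=O)[C@@H](OCc1ccccc1)[C@H](Oc1cc(OCc2ccccc2)cc(OCc2ccccc2)c1)c1ccc(OCc2ccccc2)cc1
F6 | step 11 | 8-bromo-6-[(2S,3R)-2-(benzyloxy)-3-[3,5-bis(benzyloxy)phenoxy]-3-[4-(benzyloxy)phenyl]propanoyl]-5,7,3′,4′-tetra-O-benzyl-(−)-epicatechin | O[C@@H]1Cc2c(OCc3ccccc3)c(C(=O)[C@@H](OCc3ccccc3)[C@H](Oc3cc(OCc4ccccc4)cc(OCc4ccccc4)c3)c3ccc(OCc4ccccc4)cc3)c(OCc3ccccc3)c(Br)c2O[C@@H]1c1ccc(OCc2ccccc2)c(OCc2ccccc2)c1
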